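## The problem

Compound 15 is a flavone: a benzopyranone (rings A and C fused at C4a–C8a) joined through C2–C1' to a trioxygenated phenyl ring B. It has no stereocenter, so the task is one of substitution pattern, oxidation level and chemoselectivity, not configuration. Ring A is fully substituted: C5, C6, C7 and C8 carry methoxy groups and the other two carbons are the ring fusion. Ring A must therefore be made as a hexasubstituted benzene in which one oxygen (O1) is distinguished from four methyl ethers and the single remaining carbon (C4a) carries C4. Ring B has free hydroxyls at C2' and C4' beside a methyl ether at C5'. With five aryl methyl ethers in the molecule, the phenols cannot be released by ether cleavage with boron or aluminium halides, because the C5 methoxy group peri to the C4 carbonyl would be lost first. They must travel under groups that leave under neutral conditions. The pentaoxygenated ring A is easily oxidised towards a quinone, and any reduced form of ring C contains an acid-labile 2-aryl enol ether. The feature that allows a short answer is the polarity around ring C. C4 is benzylic to C4a, whose ortho neighbour carries O1 and whose ortho and para positions (C5, C7) carry methoxy groups, so C4 can be the electrophilic methylene of an ortho-quinone methide. C2 carries ring B, whose C2' and C4' oxygens stabilise positive charge at C2, so C3–C2 can be a terminal arylacetylene that is nucleophilic at C3.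

## Retrosynthesis

**15 to 14 (two O–benzyl bonds).** The two ring B phenols are traced back to benzyl ethers in flavone 14. Benzyl is preferred to sulfonate or acetal protection for two reasons: it keeps ring B electron-rich, which the ring-forming step needs, and it leaves by hydrogenolysis in neutral solution, where none of the five methyl ethers is at risk. The forward reaction must cleave two aryl benzyl ethers faster than it reduces the C2=C3 bond.

**14 to 12 (C4=O back to C4H2).** The carbonyl oxygen is removed to give 4H-chromene 12. The C4 methylene of 12 is benzylic to ring A and allylic to the C2=C3 enol ether, and loss of hydride from it gives an aromatic benzopyrylium ion, so it is the most easily oxidised position in the molecule. Carrying C4 as a methylene is what opens the cycloaddition below; disconnections that keep the carbonyl need strong acid or strong base to close ring C. The forward oxidation must deliver oxygen to C4 and not to C2, and passes through carbinol 13.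

**12 to 7 and 10 (C3–C4 and O1–C2).** Both bonds are cut at once, the retro form of a hetero-[4+2] between ortho-quinone methide 11 and arylacetylene 10. Quinone methide 11 is released from salicyl alcohol 7 by loss of water. The neighbouring cuts (C4–C4a, or C3–C4 alone with C4 as an ester) leave O1–C2 to be made separately and tie ring A to ring B before ring C is formed. This cut is convergent and divides the molecule into two monocyclic benzenes, one with a one-carbon and one with a two-carbon side chain. The forward reaction must place ring B at C2, must favour the alkyne over self-condensation of 11 and over Friedel–Crafts attack on ring B, and must spare the benzyl ethers and the enol ether of the product.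

**7 to 6 to 5 (ring A carbon–CH2OH).** The hydroxymethyl group is traced to the formyl group of salicylaldehyde 6 and this to the ring C–H of phenol 5. Phenol 5 has a single unsubstituted position and it lies ortho to the hydroxyl, so ortho-formylation has no regiochemical choice. Isolating aldehyde 6 and reducing it is easier to control than stopping a phenol–formaldehyde condensation at the alcohol stage.

**5 to 3 to 1 (aryl C–O from aryl C–CHO, then C–CHO from C–H).** The phenolic oxygen of 5 comes from the formyl group of aldehyde 3 by Baeyer–Villiger oxidation and cleavage of formate 4. Aldehyde 3 comes from formylation of 1,2,3,4-tetramethoxybenzene 1 by way of iminium salt 2. The two free positions of 1 are equivalent, so 1 gives a single aldehyde. This sequence turns a cheap symmetric arene into the differentiated pentaoxygenated ring without any selective demethylation.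

**10 to 9 to 8 (alkyne carbon, then two O–benzyl bonds).** The terminal alkyne carbon is removed to give aldehyde 9 (one-carbon homologation in the forward sense). The benzyl groups are removed to give 2,4-dihydroxy-5-methoxybenzaldehyde 8, a catalogue compound that already has the complete ring B oxygenation pattern.

## Roads not taken

**Alternative 1: acylium closure at C4–C4a.** The cut is the C4–C4a bond. In the forward sense (Z)-3-[5-methoxy-2,4-bis(tosyloxy)phenyl]-3-(2,3,4,5-tetramethoxyphenoxy)prop-2-enoic acid A2 is treated with Eaton's reagent (P2O5 in CH3SO3H). The acylium ion attacks the only free carbon of ring A and gives the bis-tosylate flavone A1.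
- Merits: C4 arrives as a carbonyl, so there is no late oxidation and no enol ether intermediate. The site of attack on ring A is unambiguous. A2 would be built from phenol 5, so ring A needs two steps fewer than in the chosen plan. In these respects this road is better.
- Weak points: six aryl ethers and an aryl vinyl ether are exposed to a hot superacidic dehydrating medium. Protonation of the vinyl ether can return phenol 5. The tosylates are needed to keep ring B from reacting, and they must then be removed with hydroxide or a dissolving metal from a flavone whose ring C opens in base. Making A2 also requires ester hydrolysis in the presence of aryl sulfonates.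
- Comparison: the overall length is similar. The chosen plan forms ring C under a catalytic Lewis acid near room temperature and removes its protecting groups under neutral hydrogenolysis.

**Alternative 2: anionic C3–C4 closure onto a ring A ester.** The cut is C3–C4. Methyl 2-{[(Z)-3-tert-butoxy-1-[5-methoxy-2,4-bis(methoxymethoxy)phenyl]-3-oxoprop-1-en-1-yl]oxy}-3,4,5,6-tetramethoxybenzoate A4 would be lithiated at the acrylate α-carbon with LiN(i-Pr)2 at low temperature. The vinyl anion would add to the neighbouring methyl ester and give the flavone-3-carboxylate A3.
- Merits: the oxidation level is correct from the start, no acid is used in the ring closure, and the tether fixes the regiochemistry. Acid would later remove the tert-butyl ester and both methoxymethyl groups together. It is cleaner than the chosen plan in avoiding an oxidation.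
- Weak points: an α-lithiated β-aryloxyacrylate can expel the ring A phenoxide and fall back to an alkynoate. The amide base can also attack the methyl ester. After closure a carboxyl group remains at C3 and has to be removed by ester cleavage and decarboxylation. Ring A is needed as a salicylate ester, which costs an oxidation and an esterification beyond aldehyde 6.
- Comparison: this road is longer by about three steps and rests on a fragile anion. The chosen plan joins two neutral, stable fragments and leaves nothing to excise from ring C.

**Alternative 3: chromium carbene benzannulation to build ring B.** Three bonds of ring B are cut (C5'–C6', C1'–C2', C2'–C3'). 2-Ethynyl-5,6,7,8-tetramethoxy-4H-chromen-4-one A6 would be heated in THF with the alkenyl carbene (CO)5Cr=C(OMe)C(Ot-Bu)=CH2 A7. Alkyne and CO insertion followed by closure of the dienylketene would give the phenol A5.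
- Merits: the three ring B oxygens are differentiated by construction. The methyl ether comes from the carbene, the free 2'-hydroxyl from CO, and the 4'-oxygen arrives as a tert-butyl ether that mild acid removes. The chromone is already at its final oxidation level. In this differentiation it is more elegant than benzyl protection.
- Weak points: chromium is used stoichiometrically. The α-alkoxyvinyl carbene A7 is uncommon. Alkyne A6 is conjugated to the pyranone and electron-poor, the class of alkyne for which benzannulation is least efficient and least regioselective. A6 itself needs a multistep chromone synthesis on the hexasubstituted ring A.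
- Comparison: ring B is built atom by atom although the same pattern is available ready-made in aldehyde 8. The chosen plan uses that material in two steps and an iron salt as catalyst.

Key step: step 7

Remark on the chemistry: 15 has no stereocenter and the route sets none. The only stereogenic carbon that appears is C4 of the unisolated carbinol 13, which is racemic and is destroyed in the same flask.

## Route

Step 1
Reactants: 1 1,2,3,4-tetramethoxybenzene
Product: 3 2,3,4,5-tetramethoxybenzaldehyde, via iminium chloride 2 (not isolated)
Conditions: POCl3, DMF, 0 to 80 °C; then H2O, 0 °C to rt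
Reagents that add atoms: N,N-dimethylformamide CN(C)C=O; water O
Why: Vilsmeier–Haack formylation; the two free positions of 1 are equivalent and each is ortho and para to a methoxy group, the iminium group of 2 deactivates the ring against a second attack, and hydrolysis on work-up releases the aldehyde.

Step 2
Reactants: 3 2,3,4,5-tetramethoxybenzaldehyde
Product: 5 2,3,4,5-tetramethoxyphenol, via aryl formate 4 (not isolated)
Conditions: mCPBA, CH2Cl2, 0 °C to rt; aq. Na2SO3 wash; then K2CO3 (cat.), MeOH, rt, argon
Reagents that add atoms: 3-chloroperoxybenzoic acid OOC(=O)c1cccc(Cl)c1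
Why: Baeyer–Villiger oxidation (Dakin-type) of an electron-rich benzaldehyde, in which the ortho and para methoxy groups favour aryl migration to give formate 4; the formate is methanolysed only after the peracid has been destroyed, so the oxidisable phenol never meets the oxidant.

Step 3
Reactants: 5 2,3,4,5-tetramethoxyphenol
Product: 6 2-hydroxy-3,4,5,6-tetramethoxybenzaldehyde
Conditions: MgCl2, Et3N, (CH2O)n, MeCN, reflux; then aq. HCl
Reagents that add atoms: paraformaldehyde (as formaldehyde) C=O
Why: Casnati–Skattebøl ortho-formylation; formaldehyde is delivered within the magnesium phenoxide to the ortho carbon, which is the only unsubstituted position of 5, and excess formaldehyde acts as hydride acceptor to bring the new carbon to the aldehyde level.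

Step 4
Reactants: 6 2-hydroxy-3,4,5,6-tetramethoxybenzaldehyde
Product: 7 2-(hydroxymethyl)-3,4,5,6-tetramethoxyphenol
Conditions: NaBH4, MeOH, 0 °C; aq. NH4Cl quench
Reagents that add atoms: none
Why: Borohydride reduction of an aryl aldehyde; cold conditions and a near-neutral quench should keep the electron-rich salicyl alcohol from ionising to the quinone methide, and the crude alcohol is taken directly into step 7.

Step 5
Reactants: 8 2,4-dihydroxy-5-methoxybenzaldehyde
Product: 9 2,4-bis(benzyloxy)-5-methoxybenzaldehyde
Conditions: BnBr (2.5 equiv), K2CO3, DMF, 60 °C
Reagents that add atoms: benzyl bromide BrCc1ccccc1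
Why: Williamson ether synthesis; warming in DMF is needed because the 2-hydroxyl is hydrogen-bonded to the aldehyde, and the benzyl ethers keep ring B electron-rich for step 7 and leave later under neutral hydrogenolysis.

Step 6
Reactants: 9 2,4-bis(benzyloxy)-5-methoxybenzaldehyde
Product: 10 1,5-bis(benzyloxy)-2-ethynyl-4-methoxybenzene
Conditions: MeC(O)C(N2)P(O)(OMe)2, K2CO3, MeOH–THF, 0 °C to rt
Reagents that add atoms: dimethyl (1-diazo-2-oxopropyl)phosphonate CC(=O)C(=[N+]=[N-])P(=O)(OC)OC
Why: Ohira–Bestmann variant of the Seyferth–Gilbert homologation; methanolysis of the reagent releases the diazomethylphosphonate anion, which adds to the non-enolisable aldehyde, and loss of dimethyl phosphate and N2 followed by 1,2-hydride shift of the alkylidene carbene gives the terminal alkyne under conditions that spare the benzyl ethers.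

Step 7
Reactants: 7 2-(hydroxymethyl)-3,4,5,6-tetramethoxyphenol; 10 1,5-bis(benzyloxy)-2-ethynyl-4-methoxybenzene
Product: 12 2-[2,4-bis(benzyloxy)-5-methoxyphenyl]-5,6,7,8-tetramethoxy-4H-chromene, via ortho-quinone methide 11 (not isolated)
Conditions: FeCl3 (10 mol %), 4 Å molecular sieves, ClCH2CH2Cl, rt to 50 °C, argon; 7 added slowly to 10 (1.5 equiv)
Reagents that add atoms: none
Why: FeCl3 ionises the benzylic C–O bond of 7, helped by the ortho phenol and the ortho and para methoxy groups, and loss of water gives quinone methide 11. The terminal carbon of alkyne 10 attacks the exocyclic methylene of 11 (C3–C4) and gives an α-aryl vinyl cation delocalised onto the 2- and 4-benzyloxy oxygens of ring B; the ring A oxygen then captures this cation (O1–C2), a polar stepwise oxa-[4+2] with inverse electron demand. The closest known reaction type is the Lewis-acid-promoted cycloaddition of ortho-quinone methides, generated in situ from 2-hydroxybenzyl alcohols, with arylacetylenes to give 2-aryl-4H-chromenes. Ring C closes in a 6-endo sense, with O1 adding to the distal, cation-bearing alkyne carbon so that both alkyne carbons end up in the six-membered ring. No stereocenter is formed. The step needs regioselectivity, which is secured because only attack through the unsubstituted alkyne carbon puts the cation next to the donor-substituted aryl group and so places ring B at C2. It also needs chemoselectivity for the alkyne over self-condensation of 11 and over Friedel–Crafts attack on ring B, which is addressed by keeping 11 dilute through slow addition of 7 to an excess of 10. The sieves take up the released water to protect the enol ether of 12 and to suppress hydration of 10, and the low loading of FeCl3 under argon should leave the benzyl ethers intact and limit one-electron oxidation of the pentaoxygenated phenol.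

Step 8
Reactants: 12 2-[2,4-bis(benzyloxy)-5-methoxyphenyl]-5,6,7,8-tetramethoxy-4H-chromene
Product: 14 2-[2,4-bis(benzyloxy)-5-methoxyphenyl]-5,6,7,8-tetramethoxy-4H-chromen-4-one, via chromen-4-ol 13 (not isolated)
Conditions: DDQ (2.2 equiv), 1,4-dioxane–H2O (10:1), 0 °C to rt
Reagents that add atoms: water O
Why: DDQ oxidation of an activated benzylic and allylic methylene in aqueous dioxane; hydride abstraction from C4 gives the 2-arylbenzopyrylium ion, water adds at C4 to give carbinol 13 (addition at C2 is reversible and returns the cation), and a second hydride abstraction gives the ketone, while benzyl and methyl aryl ethers are inert to DDQ at this temperature.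

Step 9
Reactants: 14 2-[2,4-bis(benzyloxy)-5-methoxyphenyl]-5,6,7,8-tetramethoxy-4H-chromen-4-one
Product: 15 2-(2,4-dihydroxy-5-methoxyphenyl)-5,6,7,8-tetramethoxy-4H-chromen-4-one
Conditions: H2 (1 atm), 10% Pd/C, EtOAc–MeOH, rt
Reagents that add atoms: none
Why: Catalytic hydrogenolysis of aryl benzyl ethers; at atmospheric pressure O–benzyl cleavage should be much faster than reduction of the conjugated C2=C3 bond of a flavone, and the aryl methyl ethers are untouched.

## Compound list

1 | 1,2,3,4-tetramethoxybenzene | COc1ccc(OC)c(OC)c1OC | starting material
2 | dimethyl[(2,3,4,5-tetramethoxyphenyl)methylidene]ammonium chloride | C[N+](C)=Cc1cc(OC)c(OC)c(OC)c1OC.[Cl-] | intermediate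
3 | 2,3,4,5-tetramethoxybenzaldehyde | COc1cc(C=O)c(OC)c(OC)c1OC | intermediate
4 | 2,3,4,5-tetramethoxyphenyl formate | COc1cc(OC=O)c(OC)c(OC)c1OC | intermediate
5 | 2,3,4,5-tetramethoxyphenol | COc1cc(O)c(OC)c(OC)c1OC | intermediate
6 | 2-hydroxy-3,4,5,6-tetramethoxybenzaldehyde | COc1c(O)c(C=O)c(OC)c(OC)c1OC | intermediate
7 | 2-(hydroxymethyl)-3,4,5,6-tetramethoxyphenol | COc1c(O)c(CO)c(OC)c(OC)c1OC | intermediate
8 | 2,4-dihydroxy-5-methoxybenzaldehyde | COc1cc(C=O)c(O)cc1O | starting material
9 | 2,4-bis(benzyloxy)-5-methoxybenzaldehyde | COc1cc(C=O)c(OCc2ccccc2)cc1OCc1ccccc1 | intermediate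
10 | 1,5-bis(benzyloxy)-2-ethynyl-4-methoxybenzene | C#Cc1cc(OC)c(OCc2ccccc2)cc1OCc1ccccc1 | intermediate
11 | 2,3,4,5-tetramethoxy-6-methylidenecyclohexa-2,4-dien-1-one | C=C1C(=O)C(OC)=C(OC)C(OC)=C1OC | intermediate
12 | 2-[2,4-bis(benzyloxy)-5-methoxyphenyl]-5,6,7,8-tetramethoxy-4H-chromene | COc1cc(C2=CCc3c(OC)c(OC)c(OC)c(OC)c3O2)c(OCc2ccccc2)cc1OCc1ccccc1 | intermediate
13 | 2-[2,4-bis(benzyloxy)-5-methoxyphenyl]-5,6,7,8-tetramethoxy-4H-chromen-4-ol (racemic) | COc1cc(C2=CC(O)c3c(OC)c(OC)c(OC)c(OC)c3O2)c(OCc2ccccc2)cc1OCc1ccccc1 | intermediate
14 | 2-[2,4-bis(benzyloxy)-5-methoxyphenyl]-5,6,7,8-tetramethoxy-4H-chromen-4-one | COc1cc(-c2cc(=O)c3c(OC)c(OC)c(OC)c(OC)c3o2)c(OCc2ccccc2)cc1OCc1ccccc1 | intermediate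
15 | 2-(2,4-dihydroxy-5-methoxyphenyl)-5,6,7,8-tetramethoxy-4H-chromen-4-one | COc1cc(-c2cc(=O)c3c(OC)c(OC)c(OC)c(OC)c3o2)c(O)cc1O | target

## Step count and risk

Total steps: 9. Longest linear sequence: 7 (steps 1–4 and 7–9); the ring B branch has 2 steps (steps 5 and 6).

**Step 7 (key step).** The quinone methide may be consumed by self-condensation or by Friedel–Crafts attack on the free ring B carbon between the two benzyloxy groups, because an alkyne is a weak nucleophile. FeCl3 may also be used up by one-electron oxidation of the pentaoxygenated phenol. Released water may hydrate the alkyne or open the enol ether of the product. A redox-inert promoter such as Sc(OTf)3 would be the first adjustment within the step. The fallback makes the same two bonds one after the other without a quinone methide. It sets out from aldehyde 6 and alkyne 10.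
- Alkyne 10 is hydrated with TsOH in wet ethanol to 1-[2,4-bis(benzyloxy)-5-methoxyphenyl]ethan-1-one F1.
- Claisen–Schmidt condensation of this ketone with 6 (KOH, EtOH) forms C3–C4 and gives (E)-1-[2,4-bis(benzyloxy)-5-methoxyphenyl]-3-(2-hydroxy-3,4,5,6-tetramethoxyphenyl)prop-2-en-1-one F2.
- Hydrogenation of the enone double bond over RhCl(PPh3)3, which leaves benzyl ethers alone, gives 1-[2,4-bis(benzyloxy)-5-methoxyphenyl]-3-(2-hydroxy-3,4,5,6-tetramethoxyphenyl)propan-1-one F3.
- Cyclodehydration with catalytic TsOH in refluxing toluene with azeotropic removal of water forms O1–C2 and returns to the route at 12.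

**Step 8.** Water may be captured at C2 of the benzopyrylium ion instead of C4, which leads to ring opening to a hydroxychalcone and stalls the oxidation. The electron-rich ring A may also be attacked by excess quinone. The fallback replaces hydride abstraction by hydrogen-atom abstraction. It sets out from 12, which is treated with tert-butyl hydroperoxide and catalytic CuI to give 2-[2,4-bis(benzyloxy)-5-methoxyphenyl]-4-(tert-butylperoxy)-5,6,7,8-tetramethoxy-4H-chromene F4. Kornblum–DeLaMare fragmentation of this peroxide with Et3N returns to the route at 14.

**Step 4.** The benzylic oxygen may be lost during reduction or work-up (ionisation to the quinone methide, then hydride capture or oligomerisation), so that little intact salicyl alcohol reaches step 7. The fallback avoids the aldehyde and supplies the alcohol in masked, storable form. It sets out from phenol 5, which is condensed with PhB(OH)2 and paraformaldehyde (catalytic propionic acid, toluene, water removal; Nagata ortho-hydroxymethylation) to give 5,6,7,8-tetramethoxy-2-phenyl-4H-1,3,2-benzodioxaborinine F5. Exchange with propane-1,3-diol just before use releases the alcohol and returns to the route at 7.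

**Step 9.** The C2=C3 bond may be over-reduced to the flavanone while the hindered 2'-benzyl ether is still being cleaved. The fallback replaces hydrogenolysis by acidolysis. It sets out from 14, which is warmed in CF3CO2H with pentamethylbenzene as benzyl-cation scavenger; methyl ethers are stable to this acid. It reaches 15 directly, with no new intermediate.

## Further compounds

F1 | step 7 | 1-[2,4-bis(benzyloxy)-5-methoxyphenyl]ethan-1-one | CC(=O)c1cc(OC)c(OCc2ccccc2)cc1OCc1ccccc1
F2 | step 7 | (E)-1-[2,4-bis(benzyloxy)-5-methoxyphenyl]-3-(2-hydroxy-3,4,5,6-tetramethoxyphenyl)prop-2-en-1-one | COc1cc(C(=O)/C=C/c2c(O)c(OC)c(OC)c(OC)c2OC)c(OCc2ccccc2)cc1OCc1ccccc1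
F3 | step 7 | 1-[2,4-bis(benzyloxy)-5-methoxyphenyl]-3-(2-hydroxy-3,4,5,6-tetramethoxyphenyl)propan-1-one | COc1cc(C(=O)CCc2c(O)c(OC)c(OC)c(OC)c2OC)c(OCc2ccccc2)cc1OCc1ccccc1
F4 | step 8 | 2-[2,4-bis(benzyloxy)-5-methoxyphenyl]-4-(tert-butylperoxy)-5,6,7,8-tetramethoxy-4H-chromene (racemic) | COc1cc(C2=CC(OOC(C)(C)C)c3c(OC)c(OC)c(OC)c(OC)c3O2)c(OCc2ccccc2)cc1OCc1ccccc1
F5 | step 4 | 5,6,7,8-tetramethoxy-2-phenyl-4H-1,3,2-benzodioxaborinine | COc1c(OC)c(OC)c2COB(c3ccccc3)Oc2c1OC
F0 | step 9 | none | none
A1 | alternative 1 | 5,6,7,8-tetramethoxy-2-[5-methoxy-2,4-bis(tosyloxy)phenyl]-4H-chromen-4-one | COc1cc(-c2cc(=O)c3c(OC)c(OC)c(OC)c(OC)c3o2)c(OS(=O)(=O)c2ccc(C)cc2)cc1OS(=O)(=O)c1ccc(C)cc1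
A2 | alternative 1 | (Z)-3-[5-methoxy-2,4-bis(tosyloxy)phenyl]-3-(2,3,4,5-tetramethoxyphenoxy)prop-2-enoic acid | OC(=O)/C=C(\Oc1cc(OC)c(OC)c(OC)c1OC)c1cc(OC)c(OS(=O)(=O)c2ccc(C)cc2)cc1OS(=O)(=O)c1ccc(C)cc1
A3 | alternative 2 | tert-butyl 5,6,7,8-tetramethoxy-2-[5-methoxy-2,4-bis(methoxymethoxy)phenyl]-4-oxo-4H-chromene-3-carboxylate | COc1cc(-c2oc3c(OC)c(OC)c(OC)c(OC)c3c(=O)c2C(=O)OC(C)(C)C)c(OCOC)cc1OCOC
A4 | alternative 2 | methyl 2-{[(Z)-3-tert-butoxy-1-[5-methoxy-2,4-bis(methoxymethoxy)phenyl]-3-oxoprop-1-en-1-yl]oxy}-3,4,5,6-tetramethoxybenzoate | CC(C)(C)OC(=O)/C=C(\Oc1c(OC)c(OC)c(OC)c(OC)c1C(=O)OC)c1cc(OC)c(OCOC)cc1OCOC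
A5 | alternative 3 | 2-(4-tert-butoxy-2-hydroxy-5-methoxyphenyl)-5,6,7,8-tetramethoxy-4H-chromen-4-one | COc1cc(-c2cc(=O)c3c(OC)c(OC)c(OC)c(OC)c3o2)c(O)cc1OC(C)(C)C
A6 | alternative 3 | 2-ethynyl-5,6,7,8-tetramethoxy-4H-chromen-4-one | C#Cc1cc(=O)c2c(OC)c(OC)c(OC)c(OC)c2o1
A7 | alternative 3 | pentacarbonyl(2-tert-butoxy-1-methoxyprop-2-en-1-ylidene)chromium, (CO)5Cr=C(OMe)C(Ot-Bu)=CH2 | COC(=[Cr])C(=C)OC(C)(C)C.[C-]#[O+].[C-]#[O+].[C-]#[O+].[C-]#[O+].[C-]#[O+]
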